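## Retrosynthetic overview

1. Feature: the only carbocycle of cardopatine is a cyclobutane. C1 and C2 are neighbouring trans CH stereocentres (both R), each bonded to an sp carbon, and C3 and C4 are bare CH2 groups. C1–C2 with its two exocyclic carbons is therefore a fumarate unit, and C3–C4 is an ethylene equivalent.
2. Last disconnection: both C(sp)–C5(thiophene) bonds, by twofold Sonogashira coupling of (1R,2R)-1,2-diethynylcyclobutane with 5-bromo-2,2'-bithiophene. The four thiophene rings are bought, not built.
3. The two ethynyl groups go back by Corey–Fuchs homologation to the trans-1,2-dicarbaldehyde. This comes, through the diol, from a trans-cyclobutane-1,2-dicarbonyl compound.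
4. Key disconnection: ring bonds C1–C4 and C2–C3, by an enantioselective stepwise [2+2] cycloaddition of a fumaroyl oxazolidinone with 1,1-bis(methylthio)ethene. The catalyst is TiCl2(TADDOLate), and the C3 dithioacetal is afterwards hydrogenolysed to CH2.
5. Ring order: the cyclobutane is the one ring that is formed. Everything after it is functional-group change on the two arms.

Key step: step 3

Assumption: TiCl2(TADDOLate) from the (4R,5R)-diol is taken to leave open the Re face at the carbon alpha to the imide, as in the Diels–Alder reactions of the same catalyst, which leads to the (1R,2R) cycloadduct; if the sense proved opposite, the (4S,5S)-diol would be used and nothing else changed.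

## Route

Step 1
Reactants: 1 monomethyl fumarate [(E)-4-methoxy-4-oxobut-2-enoic acid]
Product: 2 methyl (E)-4-chloro-4-oxobut-2-enoate
Conditions: (COCl)2 (1.2 equiv), DMF (cat.), CH2Cl2, 0 °C → rt; evaporate, use crude
Reagents that add atoms: oxalyl chloride, O=C(Cl)C(=O)Cl
Why: DMF-catalysed (Vilsmeier-type) acid chloride formation activates the free acid without touching the ester or the E-alkene, and only gases form beside the product.

Step 2
Reactants: 2 methyl (E)-4-chloro-4-oxobut-2-enoate; 3 2-oxazolidinone
Product: 5 methyl (E)-4-oxo-4-(2-oxo-1,3-oxazolidin-3-yl)but-2-enoate, via lithium 2-oxooxazolidin-3-ide 4 (not isolated)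
Conditions: 3, n-BuLi (1.0 equiv), THF, −78 °C; then 2, −78 → 0 °C
Reagents that add atoms: n-butyllithium, [Li]CCCC (supplies only the lithium of 4)
Why: N-acylation of the lithiated carbamate by the acid chloride is fast at low temperature and outruns conjugate addition, so the E-configured imide with two binding carbonyl groups should be obtained.

Step 3
Reactants: 5 methyl (E)-4-oxo-4-(2-oxo-1,3-oxazolidin-3-yl)but-2-enoate; 6 1,1-bis(methylthio)ethene
Product: 7 methyl (1R,2R)-3,3-bis(methylthio)-2-(2-oxo-1,3-oxazolidine-3-carbonyl)cyclobutane-1-carboxylate (ester and imide trans)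
Conditions: TiCl2(O-i-Pr)2 (10 mol %), (4R,5R)-2-methyl-2-phenyl-α,α,α′,α′-tetraphenyl-1,3-dioxolane-4,5-dimethanol (11 mol %), 4 Å MS, toluene–petroleum ether 1:1, 0 °C; recrystallise
Reagents that add atoms: none
Why: The imide binds through both carbonyl oxygens to the tetravalent titanium of TiCl2(TADDOLate), the nucleophilic CH2 terminus of 6 adds to the carbon beta to the imide (C1–C4 bond) to give a bis(methylthio)carbenium/titanium enolate zwitterion, and the enolate carbon then collapses onto the thionium carbon (C2–C3 bond). The closest known reaction type is exactly this one, the chiral-titanium-catalysed enantioselective stepwise [2+2] cycloaddition of 3-enoyl oxazolidinones with ketene dithioacetals. The one ring closed, the cyclobutane, forms in a 4-(enolexo)-exo-trig closure. C1 is set in the conjugate addition, because the pseudo-axial aryl groups of the (4R,5R)-diol shield one face of the s-cis bound enoyl unit and 6 approaches from the face that is Re at the alpha carbon; C2 is set in the ring closure, which occurs on the same face faster than the C1–C2 bond rotates and places the imide trans to the ester, as both the E-alkene geometry and the lower strain of the trans product demand. The step needs regioselectivity (CH2 to the carbon beta to the imide and not beta to the ester), secured by two-point chelation of the imide only; it needs enantiofacial selectivity, secured by the diol; and it needs closure in preference to proton loss to an open-chain product, favoured by the low temperature, the non-polar medium and the sieves. The adduct is expected to crystallise, so its enantiomeric purity can be raised before the sulfur is removed.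

Step 4
Reactants: 7 methyl (1R,2R)-3,3-bis(methylthio)-2-(2-oxo-1,3-oxazolidine-3-carbonyl)cyclobutane-1-carboxylate
Product: 8 methyl (1R,2R)-2-(2-oxo-1,3-oxazolidine-3-carbonyl)cyclobutane-1-carboxylate
Conditions: Raney Ni (W-2, washed neutral, excess), THF–EtOH, rt
Reagents that add atoms: none
Why: Mozingo-type Raney Ni hydrogenolysis cleaves the C–S bonds under neutral conditions and turns C3 into CH2 without touching ester, imide or either stereocentre, since the cyclobutyl radical on the way has no easy ring-opening path.

Step 5
Reactants: 8 methyl (1R,2R)-2-(2-oxo-1,3-oxazolidine-3-carbonyl)cyclobutane-1-carboxylate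
Product: 9 [(1R,2R)-cyclobutane-1,2-diyl]dimethanol
Conditions: LiBH4 (4 equiv), THF, 0 °C → rt; H2O; continuous extraction (EtOAc), SiO2
Reagents that add atoms: none
Why: Borohydride reduction with LiBH4 takes both the activated exocyclic imide carbonyl and the methyl ester to primary alcohols without a basic epimerising medium, releases the oxazolidinone and should give the C2-symmetric trans diol.

Step 6
Reactants: 9 [(1R,2R)-cyclobutane-1,2-diyl]dimethanol
Product: 10 (1R,2R)-cyclobutane-1,2-dicarbaldehyde
Conditions: Dess–Martin periodinane (2.5 equiv), NaHCO3 (solid, excess), CH2Cl2, 0 °C → rt; dilute with pentane, filter through a short SiO2 pad, concentrate cold, use at once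
Reagents that add atoms: none
Why: Bicarbonate-buffered Dess–Martin oxidation is neutral and non-epimerising, and lactol or lactone formation at the half-oxidised stage is blocked because a trans-fused 3-oxabicyclo[3.2.0]heptane would be too strained.

Step 7
Reactants: 10 (1R,2R)-cyclobutane-1,2-dicarbaldehyde
Product: 11 (1R,2R)-1,2-bis(2,2-dibromoethenyl)cyclobutane
Conditions: CBr4, PPh3, Zn dust (4 equiv each), CH2Cl2, rt, 24 h (ylide pre-formed); then 10, 0 °C → rt; pentane, filter
Reagents that add atoms: carbon tetrabromide, BrC(Br)(Br)Br
Why: The first stage of the Corey–Fuchs homologation, a Wittig-type reaction of Ph3P=CBr2 pre-formed with Zn so that neither amine base nor Ph3PBr2 is present, adds the future terminal alkyne carbon to each formyl group under non-basic conditions that leave the alpha stereocentres alone.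

Step 8
Reactants: 11 (1R,2R)-1,2-bis(2,2-dibromoethenyl)cyclobutane
Product: 13 (1R,2R)-1,2-diethynylcyclobutane, via dilithium bis(acetylide) 12 (not isolated)
Conditions: n-BuLi (4.4 equiv), THF, −78 → 0 °C; H2O; extract into pentane, concentrate cold through a column, keep as a stock solution
Reagents that add atoms: n-butyllithium, [Li]CCCC (supplies only the lithium of 12)
Why: In the second stage of the Corey–Fuchs sequence, bromine–lithium exchange, alpha-elimination and a Fritsch–Buttenberg–Wiechell 1,2-hydrogen shift give each alkyne, which is deprotonated to 12 and protonated on quench, while the ring CH centres no longer carry an acidifying carbonyl group and stay untouched.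

Step 9
Reactants: 13 (1R,2R)-1,2-diethynylcyclobutane; 14 5-bromo-2,2'-bithiophene (2.2 equiv)
Product: 15 cardopatine, (1R,2R)-1,2-bis[(2,2'-bithiophen-5-yl)ethynyl]cyclobutane
Conditions: PdCl2(PPh3)2 (5 mol %), CuI (10 mol %), i-Pr2NH–THF (degassed), 55 °C, sealed vessel, dark
Reagents that add atoms: none
Why: In the twofold Sonogashira coupling, zerovalent palladium inserts into the C5–Br bond of the bromothiophene, and alkynyl transfer from the alkynylcopper formed with CuI followed by reductive elimination makes both C(sp)–C(sp2) bonds away from the stereocentres, so the (1R,2R) configuration is carried into the target.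

## Compound list

1 | monomethyl fumarate | OC(=O)/C=C/C(=O)OC | starting material
2 | methyl (E)-4-chloro-4-oxobut-2-enoate | COC(=O)/C=C/C(=O)Cl | intermediate
3 | 2-oxazolidinone | O=C1NCCO1 | starting material
4 | lithium 2-oxooxazolidin-3-ide | [Li]N1CCOC1=O | intermediate
5 | methyl (E)-4-oxo-4-(2-oxo-1,3-oxazolidin-3-yl)but-2-enoate | COC(=O)/C=C/C(=O)N1CCOC1=O | intermediate
6 | 1,1-bis(methylthio)ethene | C=C(SC)SC | starting material
7 | methyl (1R,2R)-3,3-bis(methylthio)-2-(2-oxo-1,3-oxazolidine-3-carbonyl)cyclobutane-1-carboxylate | COC(=O)[C@@H]1CC(SC)(SC)[C@H]1C(=O)N2CCOC2=O | intermediate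
8 | methyl (1R,2R)-2-(2-oxo-1,3-oxazolidine-3-carbonyl)cyclobutane-1-carboxylate | COC(=O)[C@@H]1CC[C@H]1C(=O)N2CCOC2=O | intermediate
9 | [(1R,2R)-cyclobutane-1,2-diyl]dimethanol | OC[C@@H]1CC[C@H]1CO | intermediate
10 | (1R,2R)-cyclobutane-1,2-dicarbaldehyde | O=C[C@@H]1CC[C@H]1C=O | intermediate
11 | (1R,2R)-1,2-bis(2,2-dibromoethenyl)cyclobutane | BrC(Br)=C[C@@H]1CC[C@H]1C=C(Br)Br | intermediate
12 | dilithium bis(acetylide) of (1R,2R)-1,2-diethynylcyclobutane | [Li]C#C[C@@H]1CC[C@H]1C#C[Li] | intermediate
13 | (1R,2R)-1,2-diethynylcyclobutane | C#C[C@@H]1CC[C@H]1C#C | intermediate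
14 | 5-bromo-2,2'-bithiophene | Brc1ccc(-c2cccs2)s1 | starting material
15 | cardopatine, (1R,2R)-1,2-bis[(2,2'-bithiophen-5-yl)ethynyl]cyclobutane | C(#C[C@@H]1CC[C@H]1C#Cc1ccc(-c2cccs2)s1)c1ccc(-c2cccs2)s1 | target

## Count and risks

Total step count: 9. Longest linear sequence: 9 steps (1 → 15).

**Risk 1 (step 3).**
- Enantiofacial selectivity may be eroded or inverted by a background reaction on TiCl2(O-i-Pr)2 that is not bound to the diol.
- The donor–acceptor cyclobutane may also reopen to open-chain conjugate-addition material.
- The fallback replaces catalyst control by auxiliary control. It sets out from 6 and comes back to the route at 9.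
- Compound 6 is combined with purchased bis[(1S,2R,5S)-menthyl] fumarate F1 under Et2AlCl in toluene–hexane at −78 °C. This is the known dialkylaluminium-chloride-promoted [2+2] cycloaddition type of dimenthyl fumarates with ketene acetals.
- The product should be bis[(1S,2R,5S)-menthyl] (1R,2R)-3,3-bis(methylthio)cyclobutane-1,2-dicarboxylate F2, a diastereomer that can be purified by crystallisation.
- Raney Ni then gives bis[(1S,2R,5S)-menthyl] (1R,2R)-cyclobutane-1,2-dicarboxylate F3. LiAlH4 in THF reduces both esters to diol 9, and the menthol is recovered.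

**Risk 2 (step 6).**
- The small, volatile dialdehyde may be lost on concentration, form hydrates or oligomers, or epimerise at a formyl-bearing ring carbon before both groups are olefinated.
- The fallback builds the arms one after the other, using the difference between imide and ester that is already present. Only one formyl group then exists at a time. It sets out from 8 and comes back at 11.
- NaBH4 in THF–H2O reduces only the imide, giving methyl (1R,2R)-2-(hydroxymethyl)cyclobutane-1-carboxylate F4.
- Buffered Dess–Martin oxidation gives methyl (1R,2R)-2-formylcyclobutane-1-carboxylate F5.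
- CBr4/PPh3/Zn gives methyl (1R,2R)-2-(2,2-dibromoethenyl)cyclobutane-1-carboxylate F6.
- DIBAL-H (i-Bu2AlH) in CH2Cl2 at −78 °C gives (1R,2R)-2-(2,2-dibromoethenyl)cyclobutane-1-carbaldehyde F7.
- A second CBr4/PPh3/Zn olefination gives 11.

**Risk 3 (step 9).**
- The diyne may evaporate during handling.
- It may undergo copper-mediated oxidative homocoupling.
- The reaction may stall after the first coupling, because oxidative addition to the electron-rich bromothiophene is slow.
- The fallback is a copper-free, one-pot Negishi alkynylation that never isolates the diyne. It sets out from 11 and comes back at 15.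
- n-BuLi in THF (−78 → 0 °C) gives 12, and anhydrous ZnBr2 converts it into (1R,2R)-1,2-bis[(bromozincio)ethynyl]cyclobutane F8.
- Pd(PPh3)4 and 14 (THF, rt → 50 °C) then couple both arms to give 15.

## Further compounds

F1 | step 3 | bis[(1S,2R,5S)-menthyl] fumarate (purchased) | CC(C)[C@H]1CC[C@H](C)C[C@@H]1OC(=O)/C=C/C(=O)O[C@H]2C[C@@H](C)CC[C@@H]2C(C)C
F2 | step 3 | bis[(1S,2R,5S)-menthyl] (1R,2R)-3,3-bis(methylthio)cyclobutane-1,2-dicarboxylate | CC(C)[C@H]1CC[C@H](C)C[C@@H]1OC(=O)[C@@H]2CC(SC)(SC)[C@H]2C(=O)O[C@H]3C[C@@H](C)CC[C@@H]3C(C)C
F3 | step 3 | bis[(1S,2R,5S)-menthyl] (1R,2R)-cyclobutane-1,2-dicarboxylate | CC(C)[C@H]1CC[C@H](C)C[C@@H]1OC(=O)[C@@H]2CC[C@H]2C(=O)O[C@H]3C[C@@H](C)CC[C@@H]3C(C)C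
F4 | step 6 | methyl (1R,2R)-2-(hydroxymethyl)cyclobutane-1-carboxylate | COC(=O)[C@@H]1CC[C@H]1CO
F5 | step 6 | methyl (1R,2R)-2-formylcyclobutane-1-carboxylate | COC(=O)[C@@H]1CC[C@H]1C=O
F6 | step 6 | methyl (1R,2R)-2-(2,2-dibromoethenyl)cyclobutane-1-carboxylate | COC(=O)[C@@H]1CC[C@H]1C=C(Br)Br
F7 | step 6 | (1R,2R)-2-(2,2-dibromoethenyl)cyclobutane-1-carbaldehyde | O=C[C@@H]1CC[C@H]1C=C(Br)Br
F8 | step 9 | (1R,2R)-1,2-bis[(bromozincio)ethynyl]cyclobutane | Br[Zn]C#C[C@@H]1CC[C@H]1C#C[Zn]Br
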